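## Structural features

Gancaonin G (17) is an isoflavone: a benzene ring A is fused through the C4a–C8a bond to a 4-pyranone ring C, and ring C carries a 4-hydroxyphenyl ring B on C3 through the C3–C1' bond. The molecule has no stereocentre and no stereogenic double bond, so no stereocentres stand next to each other and nothing stereochemical has to be set. Ring A is fully differentiated: a free hydroxyl at C5 (hydrogen-bonded to the C4 carbonyl), a 3-methylbut-2-enyl (prenyl) chain at C6, a methyl ether at C7 and a hydrogen at C8. The fragile parts are the prenyl group (it cyclises onto the neighbouring C5 or C7 oxygen under protic or Lewis acid and is saturated by hydrogenolysis), the pyranone (opened at C2 by hydroxide or alkoxide, photolabile at short wavelength) and the two phenols. The real difficulty is the regiochemistry of ring A: prenyl must sit at C6 and not at C8, and of three oxygens only O7 may be methylated. Phloroglucinol-based routes usually settle this by a late selective demethylation next to the acid-sensitive prenyl group. The key step exploits the contiguous array C5(OH)–C6(prenyl)–C7(OMe)–C8(H) next to the C4a–C8a fusion. This is the hydroxyl/alkyl/alkoxyl/hydrogen pattern that a vinylketene and an alkoxyalkyne deliver, and the C2=C3 double bond of a preformed 4-pyranone serves as the vinyl part and becomes the C8a–C4a fusion.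

## Logic of the disconnections

17 is cut at the O4'–Si bond, which leads to 16. The ring B phenol would intercept a ketene and an acid chloride, so it must travel masked. A silyl ether is chosen because fluoride is the one deprotection that leaves the prenyl group and the free C5 hydroxyl alone. The gain is a single inert spectator through all earlier steps; the demand is a last step that stays near neutral.

16 is cut at four bonds of ring A: C8–C8a, C7–C8, C5–C6 and C4a–C5. This removes ring A completely and leaves 7, a monocyclic pyranone that already holds ring B, and 11, an acyclic ynol ether with prenyl and methoxyl on adjacent carbons. The placement of every ring A substituent, and the difference between the free O5 and the methylated O7, then follow from connectivity alone. The demand is heavy: the forward step must turn 7 into a ketene, add it to 11 in one orientation and close the ring onto C3 of the pyranone, and the light must act on the diazo group and not on the pyranone.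

7 is cut at the bond between the ketone carbon and the diazo carbon (the future C5–C8 pair), which leads back to 5 through 6. Acylation of a diazoalkane is the most direct entry to a diazomethyl ketone, and 5 is a stable acid. The demand is an activation of the acid that releases no strong acid, so that the silyl ether and the pyranone carbonyl are not attacked.

5 is traced to 4 without cutting a skeletal bond; only the carbon–oxygen bonds of the carboxyl group are returned to the alcohol level. The hydroxymethyl group is native to the cheapest pyranone building block and needs no protection during cross-coupling. The demand is an oxidation that spares the aryl silyl ether and the electron-rich ring B.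

4 is cut at the bond between pyranone C5 and aryl C1' (the future C3–C1' bond), which gives 2 and 3. Ring B is thus joined to a finished ring C by sp2–sp2 cross-coupling, and no deoxybenzoin chemistry is needed. The demand is a base mild enough to keep both the aryl silyl ether of 3 and the triflate of 2.

2 is cut at the O–S bond, which leads to 1. The enolic hydroxyl of 1 sits on the carbon that must carry ring B, so it is the natural handle. The demand is sulfonylation of the acidic enol in the presence of the primary alcohol.

11 is cut at its C3–C4 bond (propargylic–allylic), and its triple bond is traced to the acetal carbons of 8 by double elimination through 10; the other fragment is 9. Both are bulk chemicals. The demand is alkylation at the primary terminus of 9 without base-induced isomerisation of the skipped enyne.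

## Other disconnections considered

Alternative 1: The cut is at O1–C8a and C4–C4a. In the forward step CsF would release the aryne 3,5-dimethoxy-4-(3-methylbut-2-enyl)benzyne A3 from silyl triflate A2, and A3 would insert into the oxygen–acyl bond of 4-(methoxymethoxy)phenylacetic acid A4 to give the ortho-hydroxy deoxybenzoin A1. No ring is closed.
- In its favour: the step is polar and fluoride-triggered, with no light and no diazo compound, and on operational safety it is the better of the two plans. Its regiochemistry should be fixed by the methoxyl next to the aryne bond (oxygen adds at the distal carbon), which is as well defined as the ynol ether polarisation of the chosen plan, so the two are equal on that point. Conversion of a deoxybenzoin to an isoflavone with a one-carbon electrophile is classical and better precedented than a ring closure onto a pyranone.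
- Against it: A2 is itself a hexasubstituted benzene, so the prenyl and oxygen pattern of ring A has to be built separately before the key step. After A1 the route still needs ring C closure, cleavage of the C5 methyl ether with a Lewis acid beside the prenyl group (risk of cyclisation to a chroman), and acidic removal of the methoxymethyl group with the same risk.
- Comparison: this alternative joins a finished ring A to the rest, whereas the chosen plan creates ring A with its pattern in one operation. Two bonds and no ring stand against four bonds and one ring. The step count would probably be close to double.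

Alternative 2: The cut is at the C2=C3 double bond. Ring-closing metathesis of the aryl vinyl ether and 1,1-disubstituted enone in A6, with Mo(N-2,6-iPr2C6H3)(CHCMe2Ph)[OCMe(CF3)2]2, would close ring C and give 4'-benzyloxy-5,7-dimethoxyisoflavone A5.
- In its favour: the closure is neutral and mild, the mechanism (metal alkylidene [2+2] and cycloreversion) is well understood, and the only by-product is a volatile two-carbon alkene. On mildness and mechanistic predictability it equals or betters the chosen key step.
- Against it: A5 has no prenyl group, a methyl ether on O5 and a benzyl ether on O4'. Prenylation would have to choose C6 over C8 on a 5,7-dioxygenated ring that offers no clear bias. The benzyl ether cannot be removed by hydrogenolysis without saturating the prenyl alkene, and Lewis acid removal threatens chroman formation. The molybdenum alkylidene is air- and moisture-sensitive, and the enone alkene is a sluggish partner.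
- Comparison: one bond and ring C are formed, and every ring A problem is postponed. The chosen plan forms four bonds and solves those problems in the same step. Step economy is clearly worse for this alternative.

Alternative 3: The cut is at C4a–C4 and C3–C4, with carbon monoxide as C4. Under CO with Pd(OAc)2, PCy3 and CsOPiv, zerovalent palladium would insert into the carbon–iodine bond of A8, CO would insert, and the enol ether carbon would attack the acylpalladium to close ring C and give A7.
- In its favour: the prenyl group is already at C6 before ring closure, two carbon–carbon bonds form catalytically, and ring B arrives convergently as a styryl ether. No diazo compound or light is needed, which is an operational advantage. The length up to A7 should be about equal to the length of the chosen route up to 16.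
- Against it: the iodide is flanked by two ortho oxygen substituents, which slows oxidative addition. Closure without CO uptake to a benzofuran competes. The prenyl alkene can coordinate the acylpalladium. A8 needs regiocontrolled prenylation and iodination of a phloroglucinol ether. The end still requires C5-selective demethylation and acidic removal of the methoxymethyl group beside the prenyl chain.
- Comparison: the alternative forms ring C around a prefabricated ring A; the chosen plan forms ring A around a prefabricated ring C. The chosen plan is better at the end, where only a fluoride deprotection remains, and the alternative is better in avoiding photochemistry.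

Key step: step 6

Remark on the chemistry: atom mapping of the benzannulation (diazo carbon → C8, ketone carbon → C5, pyranone C2 → C8a, pyranone C3 → C4a, alkyne C1 → C7, alkyne C2 → C6) shows that 7, 11 and 16 are mutually consistent, so no structure needed correction. Isoflavone numbering is used for 15–17, and the transient racemic intermediates 13 and 15 are drawn without configuration.

## Route

Step 1
Reactants: 1 kojic acid (5-hydroxy-2-(hydroxymethyl)-4H-pyran-4-one)
Product: 2 6-(hydroxymethyl)-4-oxo-4H-pyran-3-yl trifluoromethanesulfonate
Conditions: PhNTf2 (1.05 equiv), Et3N (1.2 equiv), DMF, 0 °C → rt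
Reagents that add atoms: N-phenylbis(trifluoromethanesulfonimide), O=S(=O)(N(c1ccccc1)S(=O)(=O)C(F)(F)F)C(F)(F)F
Why: The enolic hydroxyl of 1 (pKa about 8) is ionised by Et3N while the primary alcohol is not, and the mild triflyl donor PhNTf2 sulfonylates only the oxyanion; this is a chemoselective enol triflate formation.

Step 2
Reactants: 2 6-(hydroxymethyl)-4-oxo-4H-pyran-3-yl trifluoromethanesulfonate; 3 4-(tert-butyldimethylsilyloxy)phenylboronic acid
Product: 4 5-[4-(tert-butyldimethylsilyloxy)phenyl]-2-(hydroxymethyl)-4H-pyran-4-one
Conditions: Pd(PPh3)4 (5 mol %), K3PO4 (2 equiv), 1,4-dioxane, 80 °C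
Reagents that add atoms: none
Why: Suzuki–Miyaura cross-coupling; the electron-poor enol triflate should add readily to zerovalent palladium, and phosphate in dioxane activates the boronic acid without hydroxide or fluoride, so the aryl silyl ether and the free primary alcohol should both persist.

Step 3
Reactants: 4 5-[4-(tert-butyldimethylsilyloxy)phenyl]-2-(hydroxymethyl)-4H-pyran-4-one
Product: 5 5-[4-(tert-butyldimethylsilyloxy)phenyl]-4-oxo-4H-pyran-2-carboxylic acid
Conditions: TEMPO (0.2 equiv), PhI(OAc)2 (2.2 equiv), MeCN–H2O (1:1), rt
Reagents that add atoms: water, O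
Why: Oxoammonium (TEMPO) oxidation with PhI(OAc)2 as terminal oxidant takes the primary alcohol through the aldehyde hydrate to the acid under near-neutral conditions; the electron-poor pyranone aldehyde hydrates easily, and the aryl silyl ether and the pyranone should not be touched.

Step 4
Reactants: 5 5-[4-(tert-butyldimethylsilyloxy)phenyl]-4-oxo-4H-pyran-2-carboxylic acid
Product: 7 2-diazo-1-{5-[4-(tert-butyldimethylsilyloxy)phenyl]-4-oxo-4H-pyran-2-yl}ethanone, via acid chloride 6 (not isolated)
Conditions: 1-chloro-N,N,2-trimethylprop-1-en-1-amine (1.2 equiv), CH2Cl2, 0 °C → rt; then Me3SiCHN2 (2.0 equiv), MeCN–THF, 0 °C, dark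
Reagents that add atoms: trimethylsilyldiazomethane, C[Si](C)(C)C=[N+]=[N-]
Why: The α-chloroenamine gives acid chloride 6 without free HCl, which protects the silyl ether and avoids chlorination at the pyranone carbonyl; acylation of the diazoalkane by 6 and loss of Me3SiCl gives the diazomethyl ketone (Arndt–Eistert-type acylation), with the commercial silyl reagent in place of diazomethane.

Step 5
Reactants: 8 chloroacetaldehyde dimethyl acetal (2-chloro-1,1-dimethoxyethane); 9 prenyl bromide (1-bromo-3-methylbut-2-ene)
Product: 11 1-methoxy-5-methylhex-4-en-1-yne, via sodium methoxyacetylide 10 (not isolated)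
Conditions: NaNH2 (3.0 equiv), liq. NH3, −33 °C; then 9 (0.9 equiv), −78 → −33 °C; NH4Cl, pentane extraction, distillation under reduced pressure
Reagents that add atoms: none
Why: Sodium amide removes HCl and MeOH from the chloroacetal to give sodium methoxyacetylide, which is alkylated in situ at the primary carbon of the allylic bromide (SN2 alkylation of an alkynide, the standard route to 1-alkoxyalk-1-ynes); the methyl ether has no β-hydrogen on the alkoxy group, so the product cannot fragment by the retro-ene path of higher alkoxyalkynes.

Step 6
Reactants: 7 2-diazo-1-{5-[4-(tert-butyldimethylsilyloxy)phenyl]-4-oxo-4H-pyran-2-yl}ethanone; 11 1-methoxy-5-methylhex-4-en-1-yne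
Product: 16 4'-O-tert-butyldimethylsilyl gancaonin G (3-[4-(tert-butyldimethylsilyloxy)phenyl]-5-hydroxy-7-methoxy-6-(3-methylbut-2-enyl)-4H-chromen-4-one), via pyranonylketene 12 (not isolated), via methoxycyclobutenone 13 (not isolated), via dienylketene 14 (not isolated), via cyclohexadienone 15 (not isolated)
Conditions: 11 (2 equiv), degassed ClCH2CH2Cl (0.05 M), hν (365 nm LED, Pyrex), 20 °C; then 80 °C, dark
Reagents that add atoms: none
Why: Excitation of the diazo ketone expels N2 and the pyranonyl group migrates from the ketone carbon to the former diazo carbon (Wolff rearrangement, new C8–C8a bond), giving ketene 12. Ketene 12 adds across the electron-rich triple bond of 11 in a [2+2] cycloaddition to give cyclobutenone 13 (C5–C6 and C7–C8). Four-electron conrotatory opening of 13, thermal or photochemical, cleaves the old ketone–diazo carbon bond to give dienylketene 14, and a six-electron disrotatory electrocyclisation joins the ketene carbon to pyranone C3 (C4a–C5), closing the six-membered carbocyclic ring A as dienone 15, which enolises to the chelated C5 phenol 16. The closest known reaction type is the Danheiser benzannulation in its photochemical Wolff variant, which joins α,β-unsaturated or aryl diazomethyl ketones with alkoxy- and siloxyalkynes; here the pyranone C2=C3 bond plays the part of the alkene of an unsaturated diazo ketone. No stereocentre survives: the sp3 carbons of 13 and 15 are erased by ring opening and enolisation, and a wrong double-bond geometry in 14 is corrected by reversible reclosure to 13. The [2+2] regiochemistry is secured by the polarisation of the ynol ether, whose prenyl-bearing carbon is nucleophilic and bonds to the ketene carbonyl carbon, so prenyl ends ortho and methoxyl meta to the new hydroxyl. The ring closure has only one possible site, because pyranone C2 is flanked by O1 and C3, and C3 is the nucleophilic β-carbon of the ring enol ether, matched to the electrophilic ketene carbon. The step also needs chemoselectivity: the ketene should prefer the ynol ether over the unactivated prenyl alkene, and long-wavelength light addresses the diazo chromophore while sparing the pyranone and the product.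

Step 7
Reactants: 16 4'-O-tert-butyldimethylsilyl gancaonin G
Product: 17 gancaonin G (5-hydroxy-3-(4-hydroxyphenyl)-7-methoxy-6-(3-methylbut-2-enyl)-4H-chromen-4-one)
Conditions: Bu4NF (1.2 equiv), AcOH (1.2 equiv), THF, 0 °C
Reagents that add atoms: none
Why: Fluoride cleaves the aryl oxygen–silicon bond (fluoride-mediated desilylation); buffering with acetic acid keeps the medium near neutral, so the base-sensitive pyranone and the acid-sensitive prenyl group should both survive.

## Compound list

1 | kojic acid (5-hydroxy-2-(hydroxymethyl)-4H-pyran-4-one) | OCc1cc(=O)c(O)co1 | starting material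
2 | 6-(hydroxymethyl)-4-oxo-4H-pyran-3-yl trifluoromethanesulfonate | OCc1cc(=O)c(OS(=O)(=O)C(F)(F)F)co1 | intermediate
3 | 4-(tert-butyldimethylsilyloxy)phenylboronic acid | CC(C)(C)[Si](C)(C)Oc1ccc(B(O)O)cc1 | starting material
4 | 5-[4-(tert-butyldimethylsilyloxy)phenyl]-2-(hydroxymethyl)-4H-pyran-4-one | OCc1cc(=O)c(-c2ccc(O[Si](C)(C)C(C)(C)C)cc2)co1 | intermediate
5 | 5-[4-(tert-butyldimethylsilyloxy)phenyl]-4-oxo-4H-pyran-2-carboxylic acid | OC(=O)c1cc(=O)c(-c2ccc(O[Si](C)(C)C(C)(C)C)cc2)co1 | intermediate
6 | 5-[4-(tert-butyldimethylsilyloxy)phenyl]-4-oxo-4H-pyran-2-carbonyl chloride | ClC(=O)c1cc(=O)c(-c2ccc(O[Si](C)(C)C(C)(C)C)cc2)co1 | intermediate (not isolated)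
7 | 2-diazo-1-{5-[4-(tert-butyldimethylsilyloxy)phenyl]-4-oxo-4H-pyran-2-yl}ethanone | [N-]=[N+]=CC(=O)c1cc(=O)c(-c2ccc(O[Si](C)(C)C(C)(C)C)cc2)co1 | intermediate
8 | chloroacetaldehyde dimethyl acetal (2-chloro-1,1-dimethoxyethane) | COC(CCl)OC | starting material
9 | prenyl bromide (1-bromo-3-methylbut-2-ene) | CC(C)=CCBr | starting material
10 | sodium methoxyacetylide | COC#[C-].[Na+] | intermediate (not isolated)
11 | 1-methoxy-5-methylhex-4-en-1-yne | COC#CCC=C(C)C | intermediate
12 | {5-[4-(tert-butyldimethylsilyloxy)phenyl]-4-oxo-4H-pyran-2-yl}ketene | O=C=Cc1cc(=O)c(-c2ccc(O[Si](C)(C)C(C)(C)C)cc2)co1 | intermediate (not isolated)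
13 | 5-[4-(tert-butyldimethylsilyloxy)phenyl]-2-[2-methoxy-3-(3-methylbut-2-enyl)-4-oxocyclobut-2-en-1-yl]-4H-pyran-4-one (racemic) | COC1=C(CC=C(C)C)C(=O)C1c1cc(=O)c(-c2ccc(O[Si](C)(C)C(C)(C)C)cc2)co1 | intermediate (not isolated)
14 | (3E)-3-methoxy-2-(3-methylbut-2-enyl)-4-{5-[4-(tert-butyldimethylsilyloxy)phenyl]-4-oxo-4H-pyran-2-yl}buta-1,3-dien-1-one (ketene arm cis to the pyranonyl group) | O=C=C(CC=C(C)C)/C(OC)=C\c1cc(=O)c(-c2ccc(O[Si](C)(C)C(C)(C)C)cc2)co1 | intermediate (not isolated)
15 | 3-[4-(tert-butyldimethylsilyloxy)phenyl]-7-methoxy-6-(3-methylbut-2-enyl)-4aH-chromene-4,5-dione (racemic) | COC1=C(CC=C(C)C)C(=O)C2C(=O)C(-c3ccc(O[Si](C)(C)C(C)(C)C)cc3)=COC2=C1 | intermediate (not isolated)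
16 | 4'-O-tert-butyldimethylsilyl gancaonin G | COc1cc2occ(-c3ccc(O[Si](C)(C)C(C)(C)C)cc3)c(=O)c2c(O)c1CC=C(C)C | intermediate
17 | gancaonin G | COc1cc2occ(-c3ccc(O)cc3)c(=O)c2c(O)c1CC=C(C)C | target

## Step count and least certain steps

Total step count: 7. Longest linear sequence: 6 (steps 1, 2, 3, 4, 6, 7); step 5 is the one-step side branch.

**Step 6 (key step).** Three processes could divert it:
- competitive excitation of the pyranone chromophore, leading to skeletal photorearrangement;
- capture of the ketene by moisture or by the phenol of the product, or ketene dimerisation;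
- stalling at the cyclobutenone stage if closure onto the pyranone double bond is slower than decomposition.

The fallback generates the same ketene without light; it sets out from 7 and comes back at 16. Silver benzoate-catalysed Wolff rearrangement of 7 in aqueous dioxane with Et3N (Arndt–Eistert homologation) should give {5-[4-(tert-butyldimethylsilyloxy)phenyl]-4-oxo-4H-pyran-2-yl}acetic acid F1. The α-chloroenamine of step 4 would convert this to {5-[4-(tert-butyldimethylsilyloxy)phenyl]-4-oxo-4H-pyran-2-yl}acetyl chloride F2. Slow addition of Et3N to F2 and 11 in toluene at 0–20 °C in the dark would form ketene 12 by dehydrochlorination, which adds to 11 to give 13. Heating to 80–110 °C would carry 13 through 14 and 15 to 16.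

**Step 5.** The allylic bromide may be consumed by ammonolysis, elimination or attack at its tertiary terminus. The doubly activated methylene of the skipped enyne may be deprotonated by residual amide, with isomerisation to allene or conjugated enyne. The volatile ynol ether may also be hydrated or lost on isolation.

The fallback replaces 11 by a siloxyalkyne made without strong base at the end; it sets out from 7 and comes back at 17.
- Commercial methyl 4-methylpent-3-enoate (COC(=O)CC=C(C)C) would be homologated with CH2Br2/lithium 2,2,6,6-tetramethylpiperidide and then n-BuLi (Kowalski ester homologation) to lithium 5-methylhex-4-en-1-yn-1-olate F3.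
- O-Silylation with iPr3SiCl would give triisopropyl[(5-methylhex-4-en-1-yn-1-yl)oxy]silane F4.
- Irradiation of 7 with F4 as in step 6 should run through ketene 12, the siloxycyclobutenone F5, the siloxy dienylketene F6 and the siloxy cyclohexadienone F7 to 3-[4-(tert-butyldimethylsilyloxy)phenyl]-5-hydroxy-6-(3-methylbut-2-enyl)-7-(triisopropylsilyloxy)-4H-chromen-4-one F8.
- Bu4NF would remove both silyl groups to give wighteone (5,7-dihydroxy-3-(4-hydroxyphenyl)-6-(3-methylbut-2-enyl)-4H-chromen-4-one) F9.
- One equivalent of MeI with K2CO3 in acetone should methylate the most acidic hydroxyl, O7 (para to the carbonyl), to give 17. Over-methylation at O4' is the cost of this detour.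

**Step 4.** The diazoalkane may add as a 1,3-dipole to the electron-poor C2=C3 bond of the acylpyranone, the activating agent may attack the pyranone carbonyl, or the C-silyl diazo ketone may be desilylated incompletely.

The fallback is diazo transfer to a methyl ketone; it sets out from 4 and comes back at 7.
- Dess–Martin periodinane would oxidise 4 to 5-[4-(tert-butyldimethylsilyloxy)phenyl]-4-oxo-4H-pyran-2-carbaldehyde F10.
- MeMgBr in THF at −78 °C should add to the aldehyde faster than to the pyranone, giving 5-[4-(tert-butyldimethylsilyloxy)phenyl]-2-(1-hydroxyethyl)-4H-pyran-4-one F11 (racemic).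
- A second Dess–Martin oxidation would give 2-acetyl-5-[4-(tert-butyldimethylsilyloxy)phenyl]-4H-pyran-4-one F12.
- LiN(SiMe3)2 and CF3CO2CH2CF3 at −78 °C would give the trifluoroacetyl diketone 4,4,4-trifluoro-1-{5-[4-(tert-butyldimethylsilyloxy)phenyl]-4-oxo-4H-pyran-2-yl}butane-1,3-dione F13.
- Methanesulfonyl azide, Et3N and water in MeCN (detrifluoroacetylative diazo transfer) would convert F13 to 7.

**Step 2.** The base may cleave the aryl silyl ether, the electron-rich boronic acid may protodeboronate, or the triflate may be hydrolysed before coupling.

The fallback puts the silyl group on after the coupling; it sets out from 2 and comes back at 4.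
- Coupling of 2 with commercial 4-hydroxyphenylboronic acid (OB(O)c1ccc(O)cc1) under Pd(PPh3)4 and aqueous Na2CO3 in dimethoxyethane would give 5-(4-hydroxyphenyl)-2-(hydroxymethyl)-4H-pyran-4-one F14.
- tert-Butyldimethylsilyl chloride and imidazole in DMF would give the bis-silyl ether 5-[4-(tert-butyldimethylsilyloxy)phenyl]-2-[(tert-butyldimethylsilyloxy)methyl]-4H-pyran-4-one F15.
- Pyridinium p-toluenesulfonate in MeOH should cleave the primary alkyl silyl ether faster than the aryl silyl ether and return 4.

## Further compounds

F1 | step 6 | {5-[4-(tert-butyldimethylsilyloxy)phenyl]-4-oxo-4H-pyran-2-yl}acetic acid | OC(=O)Cc1cc(=O)c(-c2ccc(O[Si](C)(C)C(C)(C)C)cc2)co1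
F2 | step 6 | {5-[4-(tert-butyldimethylsilyloxy)phenyl]-4-oxo-4H-pyran-2-yl}acetyl chloride | ClC(=O)Cc1cc(=O)c(-c2ccc(O[Si](C)(C)C(C)(C)C)cc2)co1
F3 | step 5 | lithium 5-methylhex-4-en-1-yn-1-olate | [Li+].[O-]C#CCC=C(C)C
F4 | step 5 | triisopropyl[(5-methylhex-4-en-1-yn-1-yl)oxy]silane | CC(C)=CCC#CO[Si](C(C)C)(C(C)C)C(C)C
F5 | step 5 | 5-[4-(tert-butyldimethylsilyloxy)phenyl]-2-[3-(3-methylbut-2-enyl)-4-oxo-2-(triisopropylsilyloxy)cyclobut-2-en-1-yl]-4H-pyran-4-one (racemic) | CC(C)[Si](C(C)C)(C(C)C)OC1=C(CC=C(C)C)C(=O)C1c1cc(=O)c(-c2ccc(O[Si](C)(C)C(C)(C)C)cc2)co1
F6 | step 5 | (3E)-2-(3-methylbut-2-enyl)-4-{5-[4-(tert-butyldimethylsilyloxy)phenyl]-4-oxo-4H-pyran-2-yl}-3-(triisopropylsilyloxy)buta-1,3-dien-1-one | O=C=C(CC=C(C)C)/C(O[Si](C(C)C)(C(C)C)C(C)C)=C\c1cc(=O)c(-c2ccc(O[Si](C)(C)C(C)(C)C)cc2)co1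
F7 | step 5 | 3-[4-(tert-butyldimethylsilyloxy)phenyl]-6-(3-methylbut-2-enyl)-7-(triisopropylsilyloxy)-4aH-chromene-4,5-dione (racemic) | CC(C)[Si](C(C)C)(C(C)C)OC1=C(CC=C(C)C)C(=O)C2C(=O)C(-c3ccc(O[Si](C)(C)C(C)(C)C)cc3)=COC2=C1
F8 | step 5 | 3-[4-(tert-butyldimethylsilyloxy)phenyl]-5-hydroxy-6-(3-methylbut-2-enyl)-7-(triisopropylsilyloxy)-4H-chromen-4-one | CC(C)=CCc1c(O[Si](C(C)C)(C(C)C)C(C)C)cc2occ(-c3ccc(O[Si](C)(C)C(C)(C)C)cc3)c(=O)c2c1O
F9 | step 5 | wighteone (5,7-dihydroxy-3-(4-hydroxyphenyl)-6-(3-methylbut-2-enyl)-4H-chromen-4-one) | CC(C)=CCc1c(O)cc2occ(-c3ccc(O)cc3)c(=O)c2c1O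
F10 | step 4 | 5-[4-(tert-butyldimethylsilyloxy)phenyl]-4-oxo-4H-pyran-2-carbaldehyde | O=Cc1cc(=O)c(-c2ccc(O[Si](C)(C)C(C)(C)C)cc2)co1
F11 | step 4 | 5-[4-(tert-butyldimethylsilyloxy)phenyl]-2-(1-hydroxyethyl)-4H-pyran-4-one (racemic) | CC(O)c1cc(=O)c(-c2ccc(O[Si](C)(C)C(C)(C)C)cc2)co1
F12 | step 4 | 2-acetyl-5-[4-(tert-butyldimethylsilyloxy)phenyl]-4H-pyran-4-one | CC(=O)c1cc(=O)c(-c2ccc(O[Si](C)(C)C(C)(C)C)cc2)co1
F13 | step 4 | 4,4,4-trifluoro-1-{5-[4-(tert-butyldimethylsilyloxy)phenyl]-4-oxo-4H-pyran-2-yl}butane-1,3-dione | O=C(CC(=O)C(F)(F)F)c1cc(=O)c(-c2ccc(O[Si](C)(C)C(C)(C)C)cc2)co1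
F14 | step 2 | 5-(4-hydroxyphenyl)-2-(hydroxymethyl)-4H-pyran-4-one | OCc1cc(=O)c(-c2ccc(O)cc2)co1
F15 | step 2 | 5-[4-(tert-butyldimethylsilyloxy)phenyl]-2-[(tert-butyldimethylsilyloxy)methyl]-4H-pyran-4-one | CC(C)(C)[Si](C)(C)OCc1cc(=O)c(-c2ccc(O[Si](C)(C)C(C)(C)C)cc2)co1
A1 | alternative 1 | 1-[2-hydroxy-4,6-dimethoxy-5-(3-methylbut-2-enyl)phenyl]-2-[4-(methoxymethoxy)phenyl]ethanone | COCOc1ccc(CC(=O)c2c(O)cc(OC)c(CC=C(C)C)c2OC)cc1
A2 | alternative 1 | 3,5-dimethoxy-4-(3-methylbut-2-enyl)-2-(trimethylsilyl)phenyl trifluoromethanesulfonate | COc1cc(OS(=O)(=O)C(F)(F)F)c([Si](C)(C)C)c(OC)c1CC=C(C)C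
A3 | alternative 1 | 3,5-dimethoxy-4-(3-methylbut-2-enyl)benzyne | COC1=C(CC=C(C)C)C(OC)=CC#C1
A4 | alternative 1 | 4-(methoxymethoxy)phenylacetic acid | COCOc1ccc(CC(=O)O)cc1
A5 | alternative 2 | 4'-benzyloxy-5,7-dimethoxyisoflavone | COc1cc(OC)c2c(c1)occ(-c1ccc(OCc3ccccc3)cc1)c2=O
A6 | alternative 2 | 2-[4-(benzyloxy)phenyl]-1-[2-(ethenyloxy)-4,6-dimethoxyphenyl]prop-2-en-1-one | C=COc1cc(OC)cc(OC)c1C(=O)C(=C)c1ccc(OCc2ccccc2)cc1
A7 | alternative 3 | 5,7-dimethoxy-4'-(methoxymethoxy)-6-(3-methylbut-2-enyl)isoflavone | COCOc1ccc(-c2coc3cc(OC)c(CC=C(C)C)c(OC)c3c2=O)cc1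
A8 | alternative 3 | 1-iodo-2,4-dimethoxy-3-(3-methylbut-2-enyl)-6-{(E)-2-[4-(methoxymethoxy)phenyl]ethenyloxy}benzene | COCOc1ccc(/C=C/Oc2cc(OC)c(CC=C(C)C)c(OC)c2I)cc1
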